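## Structural features

The target is a trans-fused hydroazulene. Cyclopentane ring A (C1, C2, C3, C4, C5) shares the C1–C5 bond with cycloheptene ring B (C1, C5, C6, C7, C8, C9, C10), whose C7=C8 alkene carries the C8 methyl. All bicyclic compounds below are named on bicyclo[5.3.0]decane with these locants, not with von Baeyer locants. There are five stereocenters, (1R,4R,5S,6S,9S). The quaternary C1 (methyl), the tertiary carbinol C4 (isopropyl), C5 (H) and C6 (4-hydroxybenzoyloxy) are contiguous, and C9 (acetoxy) stands alone at the second allylic position. H5, the C6 and C9 oxygens and the isopropyl group lie on one face; the C1 methyl and the C4 hydroxyl lie on the other. The fragile parts are two different esters on the two allylic carbons that flank one trisubstituted alkene (ionisation, allylic shift, acyl migration), a free phenol on an aryl ester, and a tertiary alcohol that can dehydrate. The real difficulty is the quaternary C1 at the trans fusion of a seven-membered ring, together with telling apart two secondary oxygens that sit cis-1,4 across C7=C8, and a fully substituted C4 next to the ring fusion. The key step uses the fact that ring B, without the shared bond, falls into a three-carbon piece C8–C9–C10 with its oxygen on the central carbon and a four-carbon piece C7–C6–C5–C1 whose C5–C1 bond is part of ring A. A 2-silyloxyvinyl carbenoid and a 1-vinylcyclopentene with C1 as the substituted diene terminus map onto these pieces, and the C5=C6 alkene that is left sits where H5 and the C6 oxygen are needed.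

## Logic of the disconnections

27 goes back to 26 by masking the phenol as its acetate (aryl O–acyl bond), and 26 goes back to 24 and 25 by cutting the acyl C–O bond at C6. The aroate is put on last so that no later step can touch it, and 25 brings the whole aryl unit in one operation. The forward steps must acylate the hindered C6 hydroxyl beside a free tertiary alcohol and then remove an aryl acetate in the presence of an alkyl acetate.

24 goes back to 23 (O–Si bond at C6) and 23 to 22 (O–acetyl bond at C9). The two secondary oxygens are distinguished by their history, not by selective acylation of a diol: the C6 oxygen is carried as a silyl ether from an early stage, and the C9 hydroxyl appears late and free. The forward steps need an acetylation that leaves the tertiary carbinol alone and a desilylation that does not move the acetate.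

22 goes back to 21 by cutting the C4–isopropyl bond. This removes the C4 stereocenter and three carbons and leaves a cyclopentanone. The addition must come from the H5 face and must precede every ester, which is why both acylations stand after it.

21 goes back to 20 by masking the C4 carbonyl as the ketal, and 20 goes back to 19 by cutting the C9–H bond. The C9 stereocenter is traded for an enone. The forward reduction must deliver hydride to the face that carries the C1 methyl, so reagent control is planned.

19 goes back to 18 (the C7–H and C8–H bonds restored), 18 to 17 (C8–CO2Me bond restored), and 17 to 15 (C8–CH3 bond cut, enol silyl ether restored). The ester that the carbenoid needs is used once to make C8 a nucleophile for methylation and is then removed. The desaturation can only go to C7=C8 because C10 is flanked by the quaternary C1. The forward methylation must cleave the enol silyl ether and not the C6 silyl ether.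

15 goes back to 14 (O–Si bond) and 14 to 12 by cutting the C6–O and C5–H bonds, an anti-Markovnikov hydration of C5=C6. This hydration is placed directly after the key step: once C9 is a free ketone, borane would reduce it, and once C7=C8 is in place the two alkenes would be conjugated. The forward step must add to the face opposite the C1 methyl and leave the ester-conjugated enol ether untouched.

12 goes back to 7 and 10 through 11 by cutting C7–C8 and C1–C10. This is the strategic cut: it removes ring B and the C1 stereocenter and leaves a ring-A diene and a three-carbon diazo ester. Neither 7 nor 10 needs redesign. The ketal in 7 keeps the diene electron-rich and blocks the C4 carbonyl until step 13. The tert-butyldimethylsilyl group in 10 is robust enough for the enol ether to outlast the borane step. The forward step needs site selectivity for the vinyl group, cis-cyclopropane geometry, catalyst control of the face, and a Cope shift onto a tetrasubstituted terminus.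

7 goes back to 5 and 6 (C5–C6 bond, vinyl transfer), 5 to 3 and 4 (ketal C–O bonds), and 3 to 1 (C5–Br bond). The bromide is introduced at the only position that α-bromination of the enone allows. The ketal is made before the coupling so that the sensitive diene is never exposed to acid.

10 goes back to 9 (O–Si bond) and 9 to 8 (C=N2 bond). Both steps are standard, and a sulfonyl azide with a good safety margin is used for the diazo transfer.

## Other disconnections considered

Alternative 1: The cut is at the two ring-B C–O bonds (C6–O and C9–O), which traces both oxygens to O2 and the carbon framework to the ring-B 1,3-diene A1. In the forward sense, sensitised photo-oxygenation would add singlet oxygen suprafacially across C6=C7–C8=C9 to give endoperoxide A2, and reduction of the O–O bond would give diol A3.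
- In its favour: one step forms both C–O bonds, fixes their cis relation by the mechanism itself, and leaves the alkene at C7=C8 with no redox adjustment.
- Against it here: it says nothing about the carbon skeleton, the quaternary C1 or C4, so A1 still has to be made with three stereocenters. The face must be chosen between one that carries the isopropyl group near C6 and one that carries the C1 methyl near C10 and a hydroxyl that can steer the oxidant by hydrogen bonding. The ene reaction at the C8 methyl competes. The peroxide is base-sensitive (Kornblum–DeLaMare fragmentation). A3 shows two free allylic hydroxyls that must then be acylated differently.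
- Comparison: for the 1,4-dioxygenation alone this plan is better than the chosen one, which needs a hydroboration, a desaturation and a separate carbonyl reduction with two independent stereocontrol events. On structure it is only an endgame, whereas the chosen (4+3) step builds ring B and C1. Mechanistically both rest on a pericyclic event. On step economy it saves about three steps of oxygenation but adds the differentiation of A3 and leaves the route to A1 open. It cannot simply be grafted onto 12, whose unsaturation (C5=C6, C8=C9) is not the diene of A1.

Alternative 2: The cut is at C5–C1 and C5–C6, which traces ring B to the benzene ring of a p-tolyl group and ring A to its side chain in diazoketone A4. In the forward sense, Rh2(OAc)4 would generate a carbenoid at C5 that adds to the ipso–ortho bond, and the norcaradiene would open to trienone A5 (Buchner reaction).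
- In its favour: both rings arise in one step from a flat aromatic precursor with a cheap achiral catalyst, and the C8 methyl and the C4 carbonyl arrive in place.
- Against it here: A5 has no C1 methyl, no isopropyl group and no ring-B oxygen. Its only sp3 ring carbon is racemic and labile (enolisation, hydrogen shifts). The quaternary center would have to be made afterwards on a conjugated triene by an enantioselective conjugate addition. Three alkenes would need to be differentiated. The diazoketone calls for diazomethane.
- Comparison: on ring construction it is better than the chosen plan (two rings against one). On structure and stereochemistry the chosen plan is better, because it sets C1 in the ring-forming step and delivers an alkene and an enol ether already in the right places. Mechanistically both are divalent-rhodium carbenoid reactions followed by a pericyclic ring expansion. On step economy it is shorter to a bicycle but should be longer overall, with a second asymmetric step still to be found.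

Alternative 3: The cut is at C1–C10 and C5–C6. In the forward sense, Cu(OTf)2 with a chiral N-heterocyclic carbene ligand would add the vinyl group of alane A6 to enone 1, and the aluminium enolate would be trapped by iodoenal A7 to give aldol adduct A8.
- In its favour: C1 is set by catalysis as in the chosen plan, C5 and C6 are set in the same operation (three stereocenters against one, which is better), and the C6 oxygen arrives at the right oxidation level. The C4 ketone needs no protection, and all ring-B carbons and the C8 methyl are present after one step.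
- Against it here: no ring closes. Ring B must be closed later at C8–C9, for instance by a Nozaki–Hiyama–Kishi coupling (CrCl2, NiCl2) after the vinyl terminus has been raised to the aldehyde level, and that closure must also set C9. The enolate face at C5 is chosen only by the difference between a methyl and a vinyl group on the neighbouring quaternary carbon. The simple diastereoselection at C6 rests on a hindered aluminium enolate. A8 is a β-hydroxy ketone open to retro-aldol cleavage and dehydration. The parent vinyl alane is less accessible than substituted alkenyl alanes.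
- Comparison: it forms the same C1–C10 bond by a polar addition where the chosen plan uses a sigmatropic shift, and it is equal to the chosen plan in setting C1 by a catalyst. On step economy it could be shorter, and that is a real advantage. The chosen plan is better in that ring closure and C1 are settled in one strain-driven, stereospecific event, and the relation between C5, C6 and C1 is set by a single syn addition.

Key step: step 6

Assumption: Rh2(S-PTAD)4 is taken to attack the face of the vinyl group that gives (1R,2S)-11; if its sense is the opposite, the mirror-image catalyst Rh2(R-PTAD)4 is used and nothing else changes.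

## Steps

Step 1
Reactants: 1 3-methylcyclopent-2-en-1-one
Product: 3 2-bromo-3-methylcyclopent-2-en-1-one, via trans-2,3-dibromo-3-methylcyclopentan-1-one 2 (not isolated)
Conditions: Br2, CH2Cl2, 0 °C; then Et3N, 0 °C → rt
Reagents that add atoms: bromine, BrBr
Why: Bromine addition to the enone followed by E1cB loss of HBr from the α-bromo ketone (bromination–dehydrobromination) should give the α-bromoenone; only the C–H next to the carbonyl is acidic enough to start the elimination.

Step 2
Reactants: 3 2-bromo-3-methylcyclopent-2-en-1-one; 4 ethylene glycol
Product: 5 6-bromo-7-methyl-1,4-dioxaspiro[4.4]non-6-ene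
Conditions: p-TsOH (cat.), toluene, reflux, Dean–Stark
Reagents that add atoms: none
Why: Acid-catalysed ketalisation with azeotropic removal of water; the vinylic bromine disfavours migration of the alkene, so the double bond should stay between the bromine-bearing and the methyl-bearing carbon.

Step 3
Reactants: 5 6-bromo-7-methyl-1,4-dioxaspiro[4.4]non-6-ene; 6 tributyl(vinyl)stannane
Product: 7 7-methyl-6-vinyl-1,4-dioxaspiro[4.4]non-6-ene
Conditions: Pd(PPh3)4 (5 mol %), toluene, 110 °C
Reagents that add atoms: none
Why: Stille coupling: oxidative addition of zerovalent palladium into the vinylic C–Br bond, transmetallation from tin and reductive elimination form the C5–C6 bond under neutral conditions that spare the acid-labile allylic ketal.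

Step 4
Reactants: 8 methyl acetoacetate
Product: 9 methyl 2-diazo-3-oxobutanoate
Conditions: p-ABSA, Et3N, MeCN, 0 °C → rt
Reagents that add atoms: 4-acetamidobenzenesulfonyl azide, CC(=O)Nc1ccc(cc1)S(=O)(=O)N=[N+]=[N-]
Why: Regitz diazo transfer to the active methylene group; this sulfonyl azide is chosen for its safety margin and its sulfonamide by-product is removed by filtration.

Step 5
Reactants: 9 methyl 2-diazo-3-oxobutanoate
Product: 10 methyl 3-(tert-butyldimethylsilyloxy)-2-diazobut-3-enoate
Conditions: TBSOTf, Et3N, CH2Cl2, 0 °C
Reagents that add atoms: tert-butyldimethylsilyl triflate, CC(C)(C)[Si](C)(C)OS(=O)(=O)C(F)(F)F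
Why: Soft enolisation and O-silylation of the ketone; the diazo carbon has no hydrogen, so the enol ether can only form towards the methyl group.

Step 6
Reactants: 7 7-methyl-6-vinyl-1,4-dioxaspiro[4.4]non-6-ene; 10 methyl 3-(tert-butyldimethylsilyloxy)-2-diazobut-3-enoate
Product: 12 methyl (1R)-9-(tert-butyldimethylsilyloxy)-4,4-(ethylenedioxy)-1-methylbicyclo[5.3.0]deca-5,8-diene-8-carboxylate, via cis-divinylcyclopropane 11 (not isolated)
Conditions: Rh2(S-PTAD)4 (1 mol %), hexane, −26 °C, 10 added over 2 h; then rt → 69 °C
Reagents that add atoms: none
Why: Rh2(S-PTAD)4, dirhodium tetrakis[(S)-N-phthaloyl-(1-adamantyl)glycinate], decomposes 10 to a donor/acceptor divalent-rhodium vinylcarbenoid, which cyclopropanates the monosubstituted C6=C7 alkene of 7 with the ester trans and the silyloxyvinyl group cis to the cyclopentenyl group. The cis-divinylcyclopropane 11 then undergoes a Cope rearrangement through a boat array in which C6–C8 breaks and C1–C10 forms; the sequence is the known tandem cyclopropanation/Cope rearrangement of vinyldiazoacetates with dienes, a formal (4+3) cycloaddition. Ring B is closed by [3,3]-sigmatropic ring expansion of the three-membered ring, driven by release of its strain, and not by an end-to-end cyclisation. C1, the one new stereocenter, is not set directly: the catalyst fixes C6 and C8 of 11, and because ring A locks the C5=C1 geometry (methyl cis to C6) the boat shift passes that information to C1 stereospecifically. The step needs site selectivity for the vinyl group over the tetrasubstituted ring alkene, which sterics and the preference of the electrophilic carbenoid for a terminal alkene should secure. It also needs reaction at the carbenoid carbon and not at the vinylogous position, which the 2-silyloxy group and the non-polar solvent should secure. Since the C1 methyl has to point into the boat, the shift is expected to need warming after the carbenoid stage is complete.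

Step 7
Reactants: 12 methyl (1R)-9-(tert-butyldimethylsilyloxy)-4,4-(ethylenedioxy)-1-methylbicyclo[5.3.0]deca-5,8-diene-8-carboxylate
Product: 14 methyl (1R,5S,6S)-9-(tert-butyldimethylsilyloxy)-4,4-(ethylenedioxy)-6-hydroxy-1-methylbicyclo[5.3.0]dec-8-ene-8-carboxylate, via C6 alkylborane 13 (not isolated)
Conditions: BH3·THF, THF, 0 °C → rt; then 30% H2O2, aq. NaOAc, 0 °C → rt
Reagents that add atoms: hydrogen peroxide, OO
Why: Hydroboration–oxidation: boron should go to the less substituted C6 and hydrogen to C5 in a syn addition on the face opposite the axial C1 methyl, the facial course familiar from Δ5-steroids, which sets the trans ring fusion and the C6 hydroxyl together. The ester-conjugated, tetrasubstituted enol ether is too electron-poor and hindered to compete, and the buffered oxidation proceeds with retention at C6.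

Step 8
Reactants: 14 methyl (1R,5S,6S)-9-(tert-butyldimethylsilyloxy)-4,4-(ethylenedioxy)-6-hydroxy-1-methylbicyclo[5.3.0]dec-8-ene-8-carboxylate
Product: 15 methyl (1R,5S,6S)-6,9-bis(tert-butyldimethylsilyloxy)-4,4-(ethylenedioxy)-1-methylbicyclo[5.3.0]dec-8-ene-8-carboxylate
Conditions: TBSOTf, 2,6-lutidine, CH2Cl2, −78 → 0 °C
Reagents that add atoms: tert-butyldimethylsilyl triflate, CC(C)(C)[Si](C)(C)OS(=O)(=O)C(F)(F)F
Why: Silyl ether formation on the hindered secondary alcohol with the reactive triflate and a non-nucleophilic base; this ether has to last through heat, oxidation and organometallic steps.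

Step 9
Reactants: 15 methyl (1R,5S,6S)-6,9-bis(tert-butyldimethylsilyloxy)-4,4-(ethylenedioxy)-1-methylbicyclo[5.3.0]dec-8-ene-8-carboxylate
Product: 17 methyl (1R,5S,6S)-6-(tert-butyldimethylsilyloxy)-4,4-(ethylenedioxy)-1,8-dimethyl-9-oxobicyclo[5.3.0]decane-8-carboxylate (C8 epimers), via cesium enolate 16 (not isolated)
Conditions: CsF, MeI, DMF, 0 °C → rt
Reagents that add atoms: iodomethane, CI
Why: Fluoride-triggered enolate alkylation: fluoride should cleave only the enol silyl ether, because a stabilised β-keto ester enolate leaves silicon far more readily than a hindered secondary alkoxide, and the enolate is C-methylated by the soft electrophile. The configuration at C8 does not matter, since C8 becomes trigonal in step 11.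

Step 10
Reactants: 17 methyl (1R,5S,6S)-6-(tert-butyldimethylsilyloxy)-4,4-(ethylenedioxy)-1,8-dimethyl-9-oxobicyclo[5.3.0]decane-8-carboxylate (C8 epimers)
Product: 18 (1R,5S,6S)-6-(tert-butyldimethylsilyloxy)-4,4-(ethylenedioxy)-1,8-dimethylbicyclo[5.3.0]decan-9-one (C8 epimers)
Conditions: LiCl, H2O, DMSO, 150 °C
Reagents that add atoms: none
Why: Krapcho demethoxycarbonylation: chloride attacks the ester methyl group, the β-keto carboxylate loses CO2 and the enolate is protonated; the near-neutral medium should spare the ketal and the silyl ether.

Step 11
Reactants: 18 (1R,5S,6S)-6-(tert-butyldimethylsilyloxy)-4,4-(ethylenedioxy)-1,8-dimethylbicyclo[5.3.0]decan-9-one (C8 epimers)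
Product: 19 (1R,5S,6S)-6-(tert-butyldimethylsilyloxy)-4,4-(ethylenedioxy)-1,8-dimethylbicyclo[5.3.0]dec-7-en-9-one
Conditions: IBX, DMSO, 75 °C
Reagents that add atoms: none
Why: IBX dehydrogenation of a ketone to its enone through the enol; only the C8 side can be desaturated because C10 is flanked by the quaternary C1 and has no β-hydrogen, so the alkene should form at C7=C8 whichever enol predominates.

Step 12
Reactants: 19 (1R,5S,6S)-6-(tert-butyldimethylsilyloxy)-4,4-(ethylenedioxy)-1,8-dimethylbicyclo[5.3.0]dec-7-en-9-one
Product: 20 (1R,5S,6S,9S)-6-(tert-butyldimethylsilyloxy)-4,4-(ethylenedioxy)-1,8-dimethylbicyclo[5.3.0]dec-7-en-9-ol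
Conditions: (R)-2-methyl-CBS-oxazaborolidine (0.3 equiv), BH3·SMe2, THF, −30 °C
Reagents that add atoms: none
Why: Corey–Bakshi–Shibata reduction: the oxazaborolidine binds the carbonyl lone pair on the side of the C10 methylene, treats the α-methylvinyl arm as the large group, and should deliver hydride to the face that gives the 9S carbinol, with the C9 hydroxyl cis to the C6 oxygen. Reagent control is chosen because the axial C1 methyl may steer an unassisted hydride to the other face.

Step 13
Reactants: 20 (1R,5S,6S,9S)-6-(tert-butyldimethylsilyloxy)-4,4-(ethylenedioxy)-1,8-dimethylbicyclo[5.3.0]dec-7-en-9-ol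
Product: 21 (1R,5S,6S,9S)-6-(tert-butyldimethylsilyloxy)-9-hydroxy-1,8-dimethylbicyclo[5.3.0]dec-7-en-4-one
Conditions: PPTS, acetone–H2O (10:1), 50 °C
Reagents that add atoms: water, O
Why: Acid-catalysed ketal hydrolysis through the oxocarbenium ion and the hemiketal; the weak acid should leave the secondary silyl ether and the allylic alcohol intact and is unlikely to enolise the new ketone towards C5.

Step 14
Reactants: 21 (1R,5S,6S,9S)-6-(tert-butyldimethylsilyloxy)-9-hydroxy-1,8-dimethylbicyclo[5.3.0]dec-7-en-4-one
Product: 22 (1R,4R,5S,6S,9S)-6-(tert-butyldimethylsilyloxy)-4-isopropyl-1,8-dimethylbicyclo[5.3.0]dec-7-ene-4,9-diol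
Conditions: i-PrMgCl (3 equiv), CeCl3, THF, −78 → 0 °C
Reagents that add atoms: isopropylmagnesium chloride, CC(C)[Mg]Cl
Why: Organocerium 1,2-addition, which suppresses enolisation and β-hydride reduction; the nucleophile should enter ring A from the face of H5, away from the axial C1 methyl and the C6 substituent, so that the new hydroxyl ends cis to the C1 methyl (4R). The C9 alkoxide formed by the first equivalent is a spectator.

Step 15
Reactants: 22 (1R,4R,5S,6S,9S)-6-(tert-butyldimethylsilyloxy)-4-isopropyl-1,8-dimethylbicyclo[5.3.0]dec-7-ene-4,9-diol
Product: 23 (1R,4R,5S,6S,9S)-6-(tert-butyldimethylsilyloxy)-4-hydroxy-4-isopropyl-1,8-dimethylbicyclo[5.3.0]dec-7-en-9-yl acetate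
Conditions: Ac2O, pyridine, DMAP (cat.), CH2Cl2, 0 °C → rt
Reagents that add atoms: acetic anhydride, CC(=O)OC(C)=O
Why: Nucleophile-catalysed acylation of the only secondary hydroxyl; the hindered tertiary C4 carbinol should not react under these conditions.

Step 16
Reactants: 23 (1R,4R,5S,6S,9S)-6-(tert-butyldimethylsilyloxy)-4-hydroxy-4-isopropyl-1,8-dimethylbicyclo[5.3.0]dec-7-en-9-yl acetate
Product: 24 (1R,4R,5S,6S,9S)-4,6-dihydroxy-4-isopropyl-1,8-dimethylbicyclo[5.3.0]dec-7-en-9-yl acetate
Conditions: HF·pyridine, pyridine, THF, 0 °C → rt
Reagents that add atoms: none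
Why: Fluoride-assisted Si–O cleavage in a buffered, weakly acidic medium, which avoids the acyl migration and ester cleavage that a basic fluoride source could cause.

Step 17
Reactants: 24 (1R,4R,5S,6S,9S)-4,6-dihydroxy-4-isopropyl-1,8-dimethylbicyclo[5.3.0]dec-7-en-9-yl acetate; 25 4-acetoxybenzoyl chloride
Product: 26 (1R,4R,5S,6S,9S)-9-acetoxy-4-hydroxy-4-isopropyl-1,8-dimethylbicyclo[5.3.0]dec-7-en-6-yl 4-acetoxybenzoate
Conditions: Et3N, DMAP, CH2Cl2, 0 °C → rt
Reagents that add atoms: none
Why: DMAP-catalysed acylation of the hindered secondary C6 alcohol by the acid chloride; the tertiary alcohol should stay free and the phenol is carried as its acetate.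

Step 18
Reactants: 26 (1R,4R,5S,6S,9S)-9-acetoxy-4-hydroxy-4-isopropyl-1,8-dimethylbicyclo[5.3.0]dec-7-en-6-yl 4-acetoxybenzoate
Product: 27 (1R,4R,5S,6S,9S)-9-acetoxy-4-hydroxy-4-isopropyl-1,8-dimethylbicyclo[5.3.0]dec-7-en-6-yl 4-hydroxybenzoate (target)
Conditions: pyrrolidine (2 equiv), CH2Cl2, 0 °C
Reagents that add atoms: none
Why: Chemoselective aminolysis: the aryl acetate is an activated ester with a p-acylphenoxide leaving group and should be cleaved far faster than the allylic alkyl acetate or the hindered benzoate.

## Compound list

1 | 3-methylcyclopent-2-en-1-one | CC1=CC(=O)CC1 | starting material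
2 | trans-2,3-dibromo-3-methylcyclopentan-1-one (racemic, one enantiomer drawn) | C[C@]1(Br)CCC(=O)[C@@H]1Br | intermediate (not isolated)
3 | 2-bromo-3-methylcyclopent-2-en-1-one | CC1=C(Br)C(=O)CC1 | intermediate
4 | ethylene glycol | OCCO | starting material
5 | 6-bromo-7-methyl-1,4-dioxaspiro[4.4]non-6-ene | CC1=C(Br)C2(CC1)OCCO2 | intermediate
6 | tributyl(vinyl)stannane | C=C[Sn](CCCC)(CCCC)CCCC | starting material
7 | 7-methyl-6-vinyl-1,4-dioxaspiro[4.4]non-6-ene | C=CC1=C(C)CCC12OCCO2 | intermediate
8 | methyl acetoacetate | COC(=O)CC(C)=O | starting material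
9 | methyl 2-diazo-3-oxobutanoate | COC(=O)C(=[N+]=[N-])C(C)=O | intermediate
10 | methyl 3-(tert-butyldimethylsilyloxy)-2-diazobut-3-enoate | COC(=O)C(=[N+]=[N-])C(=C)O[Si](C)(C)C(C)(C)C | intermediate
11 | methyl (1R,2S)-1-[1-(tert-butyldimethylsilyloxy)vinyl]-2-(7-methyl-1,4-dioxaspiro[4.4]non-6-en-6-yl)cyclopropane-1-carboxylate (ester trans, silyloxyvinyl cis to the cyclopentenyl group) | COC(=O)[C@]1(C(=C)O[Si](C)(C)C(C)(C)C)C[C@H]1C2=C(C)CCC23OCCO3 | intermediate (not isolated)
12 | methyl (1R)-9-(tert-butyldimethylsilyloxy)-4,4-(ethylenedioxy)-1-methylbicyclo[5.3.0]deca-5,8-diene-8-carboxylate | COC(=O)C1=C(O[Si](C)(C)C(C)(C)C)C[C@@]2(C)CCC3(OCCO3)C2=CC1 | intermediate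
13 | methyl (1R,5R,6S)-6-boranyl-9-(tert-butyldimethylsilyloxy)-4,4-(ethylenedioxy)-1-methylbicyclo[5.3.0]dec-8-ene-8-carboxylate (H5 and boron anti to the C1 methyl) | COC(=O)C1=C(O[Si](C)(C)C(C)(C)C)C[C@@]2(C)CCC3(OCCO3)[C@@H]2[C@@H](B)C1 | intermediate (not isolated)
14 | methyl (1R,5S,6S)-9-(tert-butyldimethylsilyloxy)-4,4-(ethylenedioxy)-6-hydroxy-1-methylbicyclo[5.3.0]dec-8-ene-8-carboxylate | COC(=O)C1=C(O[Si](C)(C)C(C)(C)C)C[C@@]2(C)CCC3(OCCO3)[C@@H]2[C@@H](O)C1 | intermediate
15 | methyl (1R,5S,6S)-6,9-bis(tert-butyldimethylsilyloxy)-4,4-(ethylenedioxy)-1-methylbicyclo[5.3.0]dec-8-ene-8-carboxylate | COC(=O)C1=C(O[Si](C)(C)C(C)(C)C)C[C@@]2(C)CCC3(OCCO3)[C@@H]2[C@@H](O[Si](C)(C)C(C)(C)C)C1 | intermediate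
16 | cesium (1R,5S,6S)-6-(tert-butyldimethylsilyloxy)-4,4-(ethylenedioxy)-8-(methoxycarbonyl)-1-methylbicyclo[5.3.0]dec-8-en-9-olate | [Cs+].COC(=O)C1=C([O-])C[C@@]2(C)CCC3(OCCO3)[C@@H]2[C@@H](O[Si](C)(C)C(C)(C)C)C1 | intermediate (not isolated)
17 | methyl (1R,5S,6S)-6-(tert-butyldimethylsilyloxy)-4,4-(ethylenedioxy)-1,8-dimethyl-9-oxobicyclo[5.3.0]decane-8-carboxylate (C8 epimers) | COC(=O)C1(C)C(=O)C[C@@]2(C)CCC3(OCCO3)[C@@H]2[C@@H](O[Si](C)(C)C(C)(C)C)C1 | intermediate
18 | (1R,5S,6S)-6-(tert-butyldimethylsilyloxy)-4,4-(ethylenedioxy)-1,8-dimethylbicyclo[5.3.0]decan-9-one (C8 epimers) | CC1C(=O)C[C@@]2(C)CCC3(OCCO3)[C@@H]2[C@@H](O[Si](C)(C)C(C)(C)C)C1 | intermediate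
19 | (1R,5S,6S)-6-(tert-butyldimethylsilyloxy)-4,4-(ethylenedioxy)-1,8-dimethylbicyclo[5.3.0]dec-7-en-9-one | O=C1C[C@@]2(C)CCC3(OCCO3)[C@@H]2[C@@H](O[Si](C)(C)C(C)(C)C)C=C1C | intermediate
20 | (1R,5S,6S,9S)-6-(tert-butyldimethylsilyloxy)-4,4-(ethylenedioxy)-1,8-dimethylbicyclo[5.3.0]dec-7-en-9-ol | O[C@H]1C[C@@]2(C)CCC3(OCCO3)[C@@H]2[C@@H](O[Si](C)(C)C(C)(C)C)C=C1C | intermediate
21 | (1R,5S,6S,9S)-6-(tert-butyldimethylsilyloxy)-9-hydroxy-1,8-dimethylbicyclo[5.3.0]dec-7-en-4-one | O[C@H]1C[C@@]2(C)CCC(=O)[C@@H]2[C@@H](O[Si](C)(C)C(C)(C)C)C=C1C | intermediate
22 | (1R,4R,5S,6S,9S)-6-(tert-butyldimethylsilyloxy)-4-isopropyl-1,8-dimethylbicyclo[5.3.0]dec-7-ene-4,9-diol | O[C@H]1C[C@@]2(C)CC[C@@](O)(C(C)C)[C@@H]2[C@@H](O[Si](C)(C)C(C)(C)C)C=C1C | intermediate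
23 | (1R,4R,5S,6S,9S)-6-(tert-butyldimethylsilyloxy)-4-hydroxy-4-isopropyl-1,8-dimethylbicyclo[5.3.0]dec-7-en-9-yl acetate | CC(=O)O[C@H]1C[C@@]2(C)CC[C@@](O)(C(C)C)[C@@H]2[C@@H](O[Si](C)(C)C(C)(C)C)C=C1C | intermediate
24 | (1R,4R,5S,6S,9S)-4,6-dihydroxy-4-isopropyl-1,8-dimethylbicyclo[5.3.0]dec-7-en-9-yl acetate | CC(=O)O[C@H]1C[C@@]2(C)CC[C@@](O)(C(C)C)[C@@H]2[C@@H](O)C=C1C | intermediate
25 | 4-acetoxybenzoyl chloride | CC(=O)Oc1ccc(cc1)C(Cl)=O | starting material
26 | (1R,4R,5S,6S,9S)-9-acetoxy-4-hydroxy-4-isopropyl-1,8-dimethylbicyclo[5.3.0]dec-7-en-6-yl 4-acetoxybenzoate | CC(=O)O[C@H]1C[C@@]2(C)CC[C@@](O)(C(C)C)[C@@H]2[C@@H](OC(=O)c2ccc(OC(C)=O)cc2)C=C1C | intermediate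
27 | (1R,4R,5S,6S,9S)-9-acetoxy-4-hydroxy-4-isopropyl-1,8-dimethylbicyclo[5.3.0]dec-7-en-6-yl 4-hydroxybenzoate | CC(=O)O[C@H]1C[C@@]2(C)CC[C@@](O)(C(C)C)[C@@H]2[C@@H](OC(=O)c2ccc(O)cc2)C=C1C | target

## Step count and risks

Total step count: 18. Longest linear sequence: 16 steps (steps 1 to 3, then 6 to 18); the diazo ester branch (steps 4 and 5) has 2 steps.

**Step 6 (key step).** The sigmatropic stage is the likeliest point of failure. The C1 methyl has to turn towards the three-membered ring in the boat array, so the rearrangement may lag behind the cyclopropanation. The heating then needed can reopen the donor–acceptor cyclopropane reversibly (cis–trans isomerisation) and so leak enantiomeric purity. A hindered vinyl group with a fully substituted neighbour may also be discriminated less well by the catalyst.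

Fallback: the source of enantiomeric purity is moved from the catalyst to a later reagent-controlled step. Setting out from 12 of whatever enantiomeric purity a forced thermal rearrangement (xylene, 140 °C) delivers, steps 7 to 11 are run unchanged and the reduction of step 12 is used as a resolving step. The minor enantiomer of 19 should be reduced by the same oxazaborolidine to a 9S carbinol as well. That product is the diastereomer (1S,5R,6R,9S)-6-(tert-butyldimethylsilyloxy)-4,4-(ethylenedioxy)-1,8-dimethylbicyclo[5.3.0]dec-7-en-9-ol F1, not the enantiomer of 20, and can be removed by chromatography. The route is rejoined at 20. This holds only as far as reagent control governs both enantiomers, and it recovers purity, not yield.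

**Step 7.** Facial leakage is the main risk. The face opposite the C1 methyl is partly covered by the fold of ring B and flanked by the ketal, so some borane may add from the methyl face and give the cis fusion. A slow hydroboration would also give borane time to attack the silyloxy enoate.

Fallback: setting out from 12, dimethyldioxirane (acetone, −20 °C) should epoxidise C5=C6 and give methyl (1R)-9-(tert-butyldimethylsilyloxy)-5,6-epoxy-4,4-(ethylenedioxy)-1-methylbicyclo[5.3.0]dec-8-ene-8-carboxylate F2, with the epoxide oxygen on the face opposite the C1 methyl. The trivalent titanium reagent Cp2TiCl (from Cp2TiCl2 and Zn) with 1,4-cyclohexadiene in THF then opens the epoxide homolytically to the tertiary C5 radical with the oxygen left on C6. Hydrogen-atom capture at C5 returns the route to 14. The C6 configuration is then fixed by the epoxidation, and only the hydrogen transfer to C5 remains to be controlled.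

**Step 12.** Mismatched double stereodifferentiation is the risk. The face the catalyst selects is the one shielded by the axial C1 methyl, so reagent control may be incomplete and the reduction slow.

Fallback: substrate control followed by inversion. Setting out from 19, NaBH4 with CeCl3·7H2O in MeOH at −78 °C (Luche reduction) should attack the open face and give (1R,5S,6S,9R)-6-(tert-butyldimethylsilyloxy)-4,4-(ethylenedioxy)-1,8-dimethylbicyclo[5.3.0]dec-7-en-9-ol F3. Mitsunobu inversion (4-nitrobenzoic acid, PPh3, DIAD, toluene, 0 °C) gives (1R,5S,6S,9S)-6-(tert-butyldimethylsilyloxy)-4,4-(ethylenedioxy)-1,8-dimethylbicyclo[5.3.0]dec-7-en-9-yl 4-nitrobenzoate F4. K2CO3 in MeOH returns the route to 20.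

**Step 14.** The ketone is flanked by the substituted C5, and an isopropyl metal reagent can transfer a β-hydride (reduction) or act as a base. Enolisation towards C5 would risk loss of the ring-fusion configuration or elimination of the C6 silyloxy group.

Fallback: a nucleophile without β-hydrogens, followed by hydrogenation. Setting out from 21, isopropenylmagnesium bromide with CeCl3 in THF at −78 °C should give (1R,4S,5S,6S,9S)-6-(tert-butyldimethylsilyloxy)-4-isopropenyl-1,8-dimethylbicyclo[5.3.0]dec-7-ene-4,9-diol F5. It has the same spatial arrangement at C4 as 22; the descriptor changes only through ligand priority. H2 with RhCl(PPh3)3 in toluene at rt should saturate only the 1,1-disubstituted alkene and return the route to 22.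

**Step 17.** Acylation of the hindered C6 hydroxyl may be slow enough for acetyl transfer from the aryl acetate of the reagent to compete, which would put an acetyl group on C6.

Fallback: a phenol protecting group that cannot be transferred. Setting out from 24, Yamaguchi esterification with commercially available 4-(tert-butyldimethylsilyloxy)benzoic acid (2,4,6-trichlorobenzoyl chloride, Et3N; then DMAP, toluene) should give (1R,4R,5S,6S,9S)-9-acetoxy-4-hydroxy-4-isopropyl-1,8-dimethylbicyclo[5.3.0]dec-7-en-6-yl 4-(tert-butyldimethylsilyloxy)benzoate F6. Tetrabutylammonium fluoride buffered with AcOH (THF, 0 °C) then frees the phenol and reaches 27 directly.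

## Further compounds

F1 | step 6 | (1S,5R,6R,9S)-6-(tert-butyldimethylsilyloxy)-4,4-(ethylenedioxy)-1,8-dimethylbicyclo[5.3.0]dec-7-en-9-ol | O[C@H]1C[C@]2(C)CCC3(OCCO3)[C@H]2[C@H](O[Si](C)(C)C(C)(C)C)C=C1C
F2 | step 7 | methyl (1R)-9-(tert-butyldimethylsilyloxy)-5,6-epoxy-4,4-(ethylenedioxy)-1-methylbicyclo[5.3.0]dec-8-ene-8-carboxylate (epoxide oxygen anti to the C1 methyl) | COC(=O)C1=C(O[Si](C)(C)C(C)(C)C)C[C@@]2(C)CCC3(OCCO3)[C@@]24O[C@H]4C1
F3 | step 12 | (1R,5S,6S,9R)-6-(tert-butyldimethylsilyloxy)-4,4-(ethylenedioxy)-1,8-dimethylbicyclo[5.3.0]dec-7-en-9-ol | O[C@@H]1C[C@@]2(C)CCC3(OCCO3)[C@@H]2[C@@H](O[Si](C)(C)C(C)(C)C)C=C1C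
F4 | step 12 | (1R,5S,6S,9S)-6-(tert-butyldimethylsilyloxy)-4,4-(ethylenedioxy)-1,8-dimethylbicyclo[5.3.0]dec-7-en-9-yl 4-nitrobenzoate | O=C(O[C@H]1C[C@@]2(C)CCC3(OCCO3)[C@@H]2[C@@H](O[Si](C)(C)C(C)(C)C)C=C1C)c1ccc(cc1)[N+](=O)[O-]
F5 | step 14 | (1R,4S,5S,6S,9S)-6-(tert-butyldimethylsilyloxy)-4-isopropenyl-1,8-dimethylbicyclo[5.3.0]dec-7-ene-4,9-diol | O[C@H]1C[C@@]2(C)CC[C@@](O)(C(C)=C)[C@@H]2[C@@H](O[Si](C)(C)C(C)(C)C)C=C1C
F6 | step 17 | (1R,4R,5S,6S,9S)-9-acetoxy-4-hydroxy-4-isopropyl-1,8-dimethylbicyclo[5.3.0]dec-7-en-6-yl 4-(tert-butyldimethylsilyloxy)benzoate | CC(=O)O[C@H]1C[C@@]2(C)CC[C@@](O)(C(C)C)[C@@H]2[C@@H](OC(=O)c2ccc(O[Si](C)(C)C(C)(C)C)cc2)C=C1C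
A1 | alternative 1 | ring-B 1,3-diene (C6=C7, C8=C9) with C1 methyl, C4 hydroxyl and isopropyl and H5 as in the target | CC1=CC[C@@]2(C)CC[C@@](O)(C(C)C)[C@@H]2C=C1
A2 | alternative 1 | C6,C9-endoperoxide with C7=C8 alkene, peroxide bridge anti to the C1 methyl | O3[C@H]1C[C@@]2(C)CC[C@@](O)(C(C)C)[C@@H]2[C@@H](O3)C=C1C
A3 | alternative 1 | (1R,4R,5S,6S,9S)-4-isopropyl-1,8-dimethylbicyclo[5.3.0]dec-7-ene-4,6,9-triol | O[C@H]1C[C@@]2(C)CC[C@@](O)(C(C)C)[C@@H]2[C@@H](O)C=C1C
A4 | alternative 2 | 1-diazo-4-(4-methylphenyl)butan-2-one | Cc1ccc(CCC(=O)C=[N+]=[N-])cc1
A5 | alternative 2 | 6-methyl-3,8a-dihydroazulen-1(2H)-one (racemic) | CC1=CC=C2CCC(=O)C2C=C1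
A6 | alternative 3 | dimethyl(vinyl)alane | C=C[Al](C)C
A7 | alternative 3 | (Z)-3-iodobut-2-enal | I/C(C)=C\C=O
A8 | alternative 3 | 2,3-trans aldol adduct: 3-methyl-3-vinylcyclopentanone carrying the C6 carbinol and the (Z)-vinyl iodide at C2 | C=C[C@@]1(C)CCC(=O)[C@@H]1[C@@H](O)/C=C(C)\I
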